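**Plan**

- Retrosynthesis: the enal is traced back to the CH3 of a 2‑isopropenyl group (allylic C–H oxidation). Then the two ester C–O bonds, the side‑chain C–CH3 bond (aryl aldehyde + methyl) and the alkenyl C–CH3 bond (from C–B) are cut, then the ring bond C2–C3, and last the O1–C2 ether bond.
- Enabling feature: C3 (the benzylic carbinol of ring B) and C2 with its C(=CH2) branch form a homoallylic alcohol, and C2 also carries the ring oxygen O1. This is the imprint of a γ‑aryloxy allylmetal adding to an ortho formyl group, so the precursor is an O‑allenyl salicylaldehyde whose O1–CH=C=CH2 unit supplies C2, the branch carbon and the =CH2.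
- Forward: ring A is bought as 4‑hydroxyisophthalaldehyde. O‑propargylation and isomerisation give the allenyl ether, and ring B (the dihydrofuran) closes in a copper‑catalysed enantioselective borylative cyclisation. Methylation at boron, acetylation, methyl addition to the remaining aldehyde, angeloylation and allylic oxidation finish the target.
- Stereochemistry: C2 and C3 arise together, cis from the fused closed transition state and in absolute sense from the chiral bisphosphine on copper. The side‑chain (R)‑carbinol comes from an amino‑alcohol‑catalysed Me2Zn addition, and the (Z)‑alkene is bought with angelic acid.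

Key step: step 3

Remark: the sense of induction of the copper catalyst must be confirmed on the first run (both antipodes of Ph‑BPE are commercial); the formulae below assume the antipode that leads to the (2R,3R) series.

**Step 1**
Reactants: 1 4‑hydroxyisophthalaldehyde; 2 propargyl bromide
Product: 3 4‑(prop‑2‑yn‑1‑yloxy)benzene‑1,3‑dicarbaldehyde
Conditions: K2CO3, DMF, rt
Reagents that add atoms: propargyl bromide (compound 2), C#CCBr
Why: Williamson ether synthesis on an acidic phenol (two formyl groups) should give clean O‑alkylation; no stereocentre is involved.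

**Step 2**
Reactants: 3 4‑(prop‑2‑yn‑1‑yloxy)benzene‑1,3‑dicarbaldehyde
Product: 4 4‑(propa‑1,2‑dien‑1‑yloxy)benzene‑1,3‑dicarbaldehyde
Conditions: KOtBu (0.2 equiv), THF, 0 °C, short reaction time
Reagents that add atoms: none
Why: Base‑catalysed propargyl‑to‑allenyl prototropic isomerisation of aryl propargyl ethers is standard, and because both formyl groups are non‑enolisable a catalytic amount of KOtBu at low temperature should not start aldol chemistry; no stereocentre is involved.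

**Step 3**
Reactants: 4 4‑(propa‑1,2‑dien‑1‑yloxy)benzene‑1,3‑dicarbaldehyde
Product: 7 (2R,3R)‑3‑hydroxy‑2‑[1‑(4,4,5,5‑tetramethyl‑1,3,2‑dioxaborolan‑2‑yl)ethenyl]‑2,3‑dihydro‑1‑benzofuran‑5‑carbaldehyde, via allylcopper species 5 (not isolated), via O‑boryl ester 6 (not isolated)
Conditions: B2pin2 (1.1 equiv), CuCl (5 mol %), Ph‑BPE (6 mol %, the enantiomer that delivers the (2R,3R) alcohol), NaOtBu (10 mol %), THF, 0 °C to rt; then aq NH4Cl
Reagents that add atoms: bis(pinacolato)diboron, CC1(C)OB(OC1(C)C)B1OC(C)(C)C(C)(C)O1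
Why: A bisphosphine‑ligated Cu–Bpin species (from CuOtBu and B2pin2) adds across the terminal C=C of the aryloxyallene, boron to the central carbon and copper to CH2 on the face away from the aryloxy group, to give the (Z)‑2‑boryl allylcopper 5, which adds through its γ‑carbon (the oxygen‑bearing carbon) to the ortho formyl group in a closed six‑membered transition state; σ‑bond metathesis of the copper alkoxide with B2pin2 then gives 6 and returns Cu–Bpin. The closest known reaction type is the copper‑catalysed enantioselective borylative coupling of allenes with aldehydes, together with its intramolecular form on allene‑tethered ketones. Ring B closes in a 5‑exo‑trig mode at the carbonyl carbon, the alternative α‑attack requiring a seven‑membered ring. C2 and C3 are set together: the cis relation follows because the six‑membered transition state can only be fused cis onto the nearly flat benzo‑fused five‑membered ring (aryl equatorial, ring oxygen axial from the Z‑allyl unit), and the absolute sense is set by the chiral bisphosphine on copper. The step needs chemoselectivity for the allene over both formyl groups and for the ortho over the para formyl group: borylcupration of the electron‑poor aryloxyallene should be faster than Cu–B addition to C=O, and the intramolecular allyl transfer to the ortho aldehyde should outrun any intermolecular one.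

**Step 4**
Reactants: 7 (2R,3R)‑3‑hydroxy‑2‑[1‑(4,4,5,5‑tetramethyl‑1,3,2‑dioxaborolan‑2‑yl)ethenyl]‑2,3‑dihydro‑1‑benzofuran‑5‑carbaldehyde
Product: 8 (2R,3R)‑3‑hydroxy‑2‑(prop‑1‑en‑2‑yl)‑2,3‑dihydro‑1‑benzofuran‑5‑carbaldehyde
Conditions: MeI (3 equiv), PdCl2(dppf) (5 mol %), K3PO4, THF/H2O, 45 °C
Reagents that add atoms: methyl iodide, CI
Why: Suzuki–Miyaura coupling of an alkenyl pinacol boronate with methyl iodide should replace boron by methyl at the sp2 carbon without touching C2 or C3, and the mild temperature limits ionisation of the allylic aryl ether by zerovalent palladium.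

**Step 5**
Reactants: 8 (2R,3R)‑3‑hydroxy‑2‑(prop‑1‑en‑2‑yl)‑2,3‑dihydro‑1‑benzofuran‑5‑carbaldehyde
Product: 9 (2R,3R)‑5‑formyl‑2‑(prop‑1‑en‑2‑yl)‑2,3‑dihydro‑1‑benzofuran‑3‑yl acetate
Conditions: Ac2O, pyridine, DMAP (5 mol %), CH2Cl2, 0 °C
Reagents that add atoms: acetic anhydride, CC(=O)OC(C)=O
Why: DMAP‑catalysed acylation of the secondary benzylic alcohol occurs at oxygen, so C3 keeps its configuration, and the electron‑poor arene (para formyl group) suppresses ionisation at C3.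

**Step 6**
Reactants: 9 (2R,3R)‑5‑formyl‑2‑(prop‑1‑en‑2‑yl)‑2,3‑dihydro‑1‑benzofuran‑3‑yl acetate
Product: 10 (2R,3R)‑5‑[(1R)‑1‑hydroxyethyl]‑2‑(prop‑1‑en‑2‑yl)‑2,3‑dihydro‑1‑benzofuran‑3‑yl acetate
Conditions: Me2Zn (3 equiv), (+)‑MIB (10 mol %), toluene, 0 °C to rt; then aq NH4Cl
Reagents that add atoms: dimethylzinc, C[Zn]C
Why: Amino‑alcohol‑catalysed enantioselective addition of a dialkylzinc to an aryl aldehyde is catalyst‑controlled, (+)‑MIB being the antipode of the ligand that gives (S)‑1‑arylalkanols and therefore expected to give the (R)‑carbinol, while the acetate and the alkene are inert to Me2Zn.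

**Step 7**
Reactants: 10 (2R,3R)‑5‑[(1R)‑1‑hydroxyethyl]‑2‑(prop‑1‑en‑2‑yl)‑2,3‑dihydro‑1‑benzofuran‑3‑yl acetate; 11 angelic acid
Product: 13 (1R)‑1‑[(2R,3R)‑3‑acetoxy‑2‑(prop‑1‑en‑2‑yl)‑2,3‑dihydro‑1‑benzofuran‑5‑yl]ethyl (2Z)‑2‑methylbut‑2‑enoate, via mixed anhydride 12 (not isolated)
Conditions: 11, 2,4,6‑trichlorobenzoyl chloride, Et3N, toluene, rt; then 10, toluene, 60 °C
Reagents that add atoms: angelic acid (compound 11), C/C=C(/C)C(=O)O
Why: Yamaguchi esterification through the preformed mixed anhydride, run without a nucleophilic amine catalyst, should acylate the alcohol at oxygen with retention at the carbinol carbon and without Z‑to‑E isomerisation of the angeloyl group.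

**Step 8**
Reactants: 13 (1R)‑1‑[(2R,3R)‑3‑acetoxy‑2‑(prop‑1‑en‑2‑yl)‑2,3‑dihydro‑1‑benzofuran‑5‑yl]ethyl (2Z)‑2‑methylbut‑2‑enoate
Product: 14 (1R)‑1‑[(2R,3R)‑3‑acetoxy‑2‑(3‑hydroxyprop‑1‑en‑2‑yl)‑2,3‑dihydro‑1‑benzofuran‑5‑yl]ethyl (2Z)‑2‑methylbut‑2‑enoate
Conditions: SeO2 (0.5 equiv), tBuOOH (2 equiv), CH2Cl2, rt
Reagents that add atoms: selenium dioxide, O=[Se]=O; tert‑butyl hydroperoxide, CC(C)(C)OO
Why: Riley allylic oxidation (ene reaction, then 2,3‑sigmatropic shift) should hydroxylate the methyl group of the electron‑richer 1,1‑disubstituted alkene, as known for 2‑isopropenyl‑2,3‑dihydrobenzofurans, while the conjugated angelate alkene is deactivated; no stereocentre is touched.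

**Step 9**
Reactants: 14 (1R)‑1‑[(2R,3R)‑3‑acetoxy‑2‑(3‑hydroxyprop‑1‑en‑2‑yl)‑2,3‑dihydro‑1‑benzofuran‑5‑yl]ethyl (2Z)‑2‑methylbut‑2‑enoate
Product: 15 (1R)‑1‑[(2R,3R)‑3‑acetoxy‑2‑(3‑oxoprop‑1‑en‑2‑yl)‑2,3‑dihydro‑1‑benzofuran‑5‑yl]ethyl (2Z)‑2‑methylbut‑2‑enoate (target)
Conditions: MnO2 (excess), CH2Cl2, rt
Reagents that add atoms: none
Why: MnO2 oxidises allylic alcohols to enals under neutral heterogeneous conditions, which avoids bases that could open the aryl ether next to the new acrolein unit or eliminate the C3 acetate.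

**Compound list**

1 | 4‑hydroxyisophthalaldehyde (4‑hydroxybenzene‑1,3‑dicarbaldehyde) | O=Cc1ccc(O)c(C=O)c1 | starting material
2 | propargyl bromide (3‑bromoprop‑1‑yne) | C#CCBr | starting material
3 | 4‑(prop‑2‑yn‑1‑yloxy)benzene‑1,3‑dicarbaldehyde | O=Cc1ccc(OCC#C)c(C=O)c1 | intermediate
4 | 4‑(propa‑1,2‑dien‑1‑yloxy)benzene‑1,3‑dicarbaldehyde | O=Cc1ccc(OC=C=C)c(C=O)c1 | intermediate
5 | (Z)‑3‑(2,4‑diformylphenoxy)‑2‑(4,4,5,5‑tetramethyl‑1,3,2‑dioxaborolan‑2‑yl)prop‑2‑en‑1‑ylcopper, formed in the flask, bisphosphine on copper omitted | O=Cc1ccc(O/C=C(\C[Cu])B2OC(C)(C)C(C)(C)O2)c(C=O)c1 | intermediate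
6 | (2R,3R)‑3‑[(4,4,5,5‑tetramethyl‑1,3,2‑dioxaborolan‑2‑yl)oxy]‑2‑[1‑(4,4,5,5‑tetramethyl‑1,3,2‑dioxaborolan‑2‑yl)ethenyl]‑2,3‑dihydro‑1‑benzofuran‑5‑carbaldehyde, formed in the flask | C=C(B1OC(C)(C)C(C)(C)O1)[C@H]2Oc3ccc(C=O)cc3[C@H]2OB4OC(C)(C)C(C)(C)O4 | intermediate
7 | (2R,3R)‑3‑hydroxy‑2‑[1‑(4,4,5,5‑tetramethyl‑1,3,2‑dioxaborolan‑2‑yl)ethenyl]‑2,3‑dihydro‑1‑benzofuran‑5‑carbaldehyde | C=C(B1OC(C)(C)C(C)(C)O1)[C@H]2Oc3ccc(C=O)cc3[C@H]2O | intermediate
8 | (2R,3R)‑3‑hydroxy‑2‑(prop‑1‑en‑2‑yl)‑2,3‑dihydro‑1‑benzofuran‑5‑carbaldehyde | C=C(C)[C@H]1Oc2ccc(C=O)cc2[C@H]1O | intermediate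
9 | (2R,3R)‑5‑formyl‑2‑(prop‑1‑en‑2‑yl)‑2,3‑dihydro‑1‑benzofuran‑3‑yl acetate | C=C(C)[C@H]1Oc2ccc(C=O)cc2[C@H]1OC(C)=O | intermediate
10 | (2R,3R)‑5‑[(1R)‑1‑hydroxyethyl]‑2‑(prop‑1‑en‑2‑yl)‑2,3‑dihydro‑1‑benzofuran‑3‑yl acetate | C=C(C)[C@H]1Oc2ccc([C@@H](C)O)cc2[C@H]1OC(C)=O | intermediate
11 | angelic acid, (2Z)‑2‑methylbut‑2‑enoic acid | C/C=C(/C)C(=O)O | starting material
12 | (2Z)‑2‑methylbut‑2‑enoic 2,4,6‑trichlorobenzoic anhydride, formed in the flask | C/C=C(/C)C(=O)OC(=O)c1c(Cl)cc(Cl)cc1Cl | intermediate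
13 | (1R)‑1‑[(2R,3R)‑3‑acetoxy‑2‑(prop‑1‑en‑2‑yl)‑2,3‑dihydro‑1‑benzofuran‑5‑yl]ethyl (2Z)‑2‑methylbut‑2‑enoate | C=C(C)[C@H]1Oc2ccc([C@@H](C)OC(=O)/C(C)=C\C)cc2[C@H]1OC(C)=O | intermediate
14 | (1R)‑1‑[(2R,3R)‑3‑acetoxy‑2‑(3‑hydroxyprop‑1‑en‑2‑yl)‑2,3‑dihydro‑1‑benzofuran‑5‑yl]ethyl (2Z)‑2‑methylbut‑2‑enoate | C=C(CO)[C@H]1Oc2ccc([C@@H](C)OC(=O)/C(C)=C\C)cc2[C@H]1OC(C)=O | intermediate
15 | (1R)‑1‑[(2R,3R)‑3‑acetoxy‑2‑(3‑oxoprop‑1‑en‑2‑yl)‑2,3‑dihydro‑1‑benzofuran‑5‑yl]ethyl (2Z)‑2‑methylbut‑2‑enoate | C=C(C=O)[C@H]1Oc2ccc([C@@H](C)OC(=O)/C(C)=C\C)cc2[C@H]1OC(C)=O | target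

**Step count and risks**

Total step count: 9. Longest linear sequence: 9 steps (from 1 to 15).

Steps most likely to fail:

1. Step 3. What may go wrong: incomplete enantio‑induction by the copper catalyst, competing boryl addition to a formyl group, or allyl transfer between molecules instead of within one. Fallback, setting out from 4: a nickel‑catalysed alkylative cyclisation of the allenyl aldehyde with Me2Zn (Ni(cod)2 as catalyst, THF, 0 °C) should close the same ring bond and deliver methyl to the central allene carbon. This gives, without a boron stage, racemic cis‑3‑hydroxy‑2‑(prop‑1‑en‑2‑yl)‑2,3‑dihydro‑1‑benzofuran‑5‑carbaldehyde F1. A lipase‑mediated kinetic resolution (immobilised Candida antarctica lipase B, vinyl acetate, MTBE) is then expected to acylate the (2S,3S) antipode to (2S,3S)‑5‑formyl‑2‑(prop‑1‑en‑2‑yl)‑2,3‑dihydro‑1‑benzofuran‑3‑yl acetate F2 and to leave the (2R,3R) alcohol, which is 8, where the route is rejoined. Should the enzyme prefer the other antipode, the acetate obtained is 9 itself and the route is rejoined there.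

2. Step 8. What may go wrong: loss of site selectivity between the isopropenyl and the angelate alkene, over‑oxidation, or acid‑promoted ionisation of the benzylic esters together with Z‑to‑E drift of the angelate. Fallback, setting out from 9: the allylic oxidation is moved ahead of the angeloylation and the new hydroxyl is carried under a silyl group. SeO2/tBuOOH on 9 should give (2R,3R)‑5‑formyl‑2‑(3‑hydroxyprop‑1‑en‑2‑yl)‑2,3‑dihydro‑1‑benzofuran‑3‑yl acetate F3. TBSCl and imidazole give (2R,3R)‑2‑[3‑(tert‑butyldimethylsilyloxy)prop‑1‑en‑2‑yl]‑5‑formyl‑2,3‑dihydro‑1‑benzofuran‑3‑yl acetate F4. Me2Zn with (+)‑MIB gives (2R,3R)‑2‑[3‑(tert‑butyldimethylsilyloxy)prop‑1‑en‑2‑yl]‑5‑[(1R)‑1‑hydroxyethyl]‑2,3‑dihydro‑1‑benzofuran‑3‑yl acetate F5. Mixed‑anhydride angeloylation as in step 7 gives (1R)‑1‑{(2R,3R)‑3‑acetoxy‑2‑[3‑(tert‑butyldimethylsilyloxy)prop‑1‑en‑2‑yl]‑2,3‑dihydro‑1‑benzofuran‑5‑yl}ethyl (2Z)‑2‑methylbut‑2‑enoate F6. HF·pyridine in THF at 0 °C then removes the silyl group and the route is rejoined at 14.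

3. Step 6. What may go wrong: slow or poorly face‑selective methyl transfer to the deactivated (para‑alkoxy) aldehyde. Fallback, setting out from 9: the stereocentre is set by reduction instead of addition. MeTi(OiPr)3 in THF at −40 °C, which is chemoselective for the aldehyde over the acetate, should give (2R,3R)‑5‑(1‑hydroxyethyl)‑2‑(prop‑1‑en‑2‑yl)‑2,3‑dihydro‑1‑benzofuran‑3‑yl acetate as both epimers at the carbinol carbon F7. Dess–Martin periodinane gives (2R,3R)‑5‑acetyl‑2‑(prop‑1‑en‑2‑yl)‑2,3‑dihydro‑1‑benzofuran‑3‑yl acetate F8. Asymmetric transfer hydrogenation with RuCl[(R,R)‑TsDPEN](p‑cymene) and HCO2H/Et3N, which gives (R)‑1‑arylethanols from aryl methyl ketones and tolerates the alkene and the acetate, rejoins the route at 10.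

**Further compounds**

F1 | step 3 | racemic cis‑3‑hydroxy‑2‑(prop‑1‑en‑2‑yl)‑2,3‑dihydro‑1‑benzofuran‑5‑carbaldehyde | C=C(C)[C@H]1Oc2ccc(C=O)cc2[C@H]1O.C=C(C)[C@@H]1Oc2ccc(C=O)cc2[C@@H]1O
F2 | step 3 | (2S,3S)‑5‑formyl‑2‑(prop‑1‑en‑2‑yl)‑2,3‑dihydro‑1‑benzofuran‑3‑yl acetate | C=C(C)[C@@H]1Oc2ccc(C=O)cc2[C@@H]1OC(C)=O
F3 | step 8 | (2R,3R)‑5‑formyl‑2‑(3‑hydroxyprop‑1‑en‑2‑yl)‑2,3‑dihydro‑1‑benzofuran‑3‑yl acetate | C=C(CO)[C@H]1Oc2ccc(C=O)cc2[C@H]1OC(C)=O
F4 | step 8 | (2R,3R)‑2‑[3‑(tert‑butyldimethylsilyloxy)prop‑1‑en‑2‑yl]‑5‑formyl‑2,3‑dihydro‑1‑benzofuran‑3‑yl acetate | C=C(CO[Si](C)(C)C(C)(C)C)[C@H]1Oc2ccc(C=O)cc2[C@H]1OC(C)=O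
F5 | step 8 | (2R,3R)‑2‑[3‑(tert‑butyldimethylsilyloxy)prop‑1‑en‑2‑yl]‑5‑[(1R)‑1‑hydroxyethyl]‑2,3‑dihydro‑1‑benzofuran‑3‑yl acetate | C=C(CO[Si](C)(C)C(C)(C)C)[C@H]1Oc2ccc([C@@H](C)O)cc2[C@H]1OC(C)=O
F6 | step 8 | (1R)‑1‑{(2R,3R)‑3‑acetoxy‑2‑[3‑(tert‑butyldimethylsilyloxy)prop‑1‑en‑2‑yl]‑2,3‑dihydro‑1‑benzofuran‑5‑yl}ethyl (2Z)‑2‑methylbut‑2‑enoate | C=C(CO[Si](C)(C)C(C)(C)C)[C@H]1Oc2ccc([C@@H](C)OC(=O)/C(C)=C\C)cc2[C@H]1OC(C)=O
F7 | step 6 | (2R,3R)‑5‑(1‑hydroxyethyl)‑2‑(prop‑1‑en‑2‑yl)‑2,3‑dihydro‑1‑benzofuran‑3‑yl acetate, both epimers at the carbinol carbon | C=C(C)[C@H]1Oc2ccc(C(C)O)cc2[C@H]1OC(C)=O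
F8 | step 6 | (2R,3R)‑5‑acetyl‑2‑(prop‑1‑en‑2‑yl)‑2,3‑dihydro‑1‑benzofuran‑3‑yl acetate | C=C(C)[C@H]1Oc2ccc(C(C)=O)cc2[C@H]1OC(C)=O
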